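**Plan**

- Retrosynthesis: the five O–Si bonds are cut first, then the C6–C1'' aryl–allyl bond (giving a C6 arylzinc and a (2E,6R)-allylic acetate), then C6–I, then the C2–C1' bond of the flavanone (giving a chromone and a B-ring boronic acid).
- Forward: the benzopyranone is bought as 5,7-dihydroxychromone. The B ring is added at C2 by asymmetric 1,4-addition, iodine is placed at C6, and the chain is made in three steps from geranyl acetate. The two halves are joined at C6–C1'' and all silyl groups are removed in one operation.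
- Enabling feature: the six-membered C5–OH···O=C4 hydrogen-bonded chelate of the A ring/pyranone. It keeps O5 free when O7 is silylated, and the only open ortho carbon of O5 is C6 (the other is the ring-fusion carbon C4a), so iodine, and then zinc, sit exactly there.
- The chain's C1''–C2''=C3'' unit ionises to a syn η3-allyl-palladium complex that keeps the E geometry and couples at its CH2 end.
- Stereochemistry: C2 (S) comes from ligand-controlled aryl delivery to the Re face of chromone C2. C6'' (R) comes from Shi epoxidation and is retained in the epoxide-to-allylic-alcohol isomerisation. The 2''E olefin comes from geranyl acetate.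

Key step: step 10

Remark: TBS = tert-butyldimethylsilyl. The sense of induction in step 4 is assigned by analogy with additions of the same ligand class to cyclic enones; the antipodal ligand would serve if the opposite sense were found.

**Step 1**
Reactants: 1 5,7-dihydroxy-4H-chromen-4-one
Product: 2 7-(TBSO)-5-hydroxy-4H-chromen-4-one
Conditions: TBSCl (1.05 equiv), imidazole, DMF, 0 °C
Reagents that add atoms: tert-butyldimethylsilyl chloride, CC(C)(C)[Si](C)(C)Cl
Why: Silyl etherification; the 7-OH (para to the carbonyl, most acidic, unhindered) should react while the 5-OH stays locked in its hydrogen bond to C4=O.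

**Step 2**
Reactants: 3 3-methoxybenzene-1,2-diol (3-methoxycatechol)
Product: 4 1,2-bis(TBSO)-3-methoxybenzene
Conditions: TBSCl (2.3 equiv), imidazole, DMF, rt
Reagents that add atoms: tert-butyldimethylsilyl chloride, CC(C)(C)[Si](C)(C)Cl
Why: Routine imidazole-promoted bis-silylation of a catechol; the bulky ethers later steer the C–H borylation and last to the final step.

**Step 3**
Reactants: 4 1,2-bis(TBSO)-3-methoxybenzene
Product: 6 [3,4-bis(TBSO)-5-methoxyphenyl]boronic acid, via aryl pinacol boronate 5 (not isolated)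
Conditions: [Ir(OMe)(cod)]2 (cat.), 4,4'-di-tert-butyl-2,2'-bipyridine (cat.), B2pin2, THF, 80 °C; then NaIO4, NH4OAc, acetone/H2O, rt
Reagents that add atoms: bis(pinacolato)diboron, CC1(C)OB(OC1(C)C)B1OC(C)(C)C(C)(C)O1; water, O
Why: Sterically governed iridium-catalysed aromatic C–H borylation should take place only at C5, the one ring C–H without an ortho substituent, and buffered periodate cleavage of the pinacol ester frees the boronic acid without touching the aryl silyl ethers.

**Step 4**
Reactants: 2 7-(TBSO)-5-hydroxy-4H-chromen-4-one; 6 [3,4-bis(TBSO)-5-methoxyphenyl]boronic acid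
Product: 7 (2S)-2-[3,4-bis(TBSO)-5-methoxyphenyl]-7-(TBSO)-5-hydroxychroman-4-one
Conditions: [Rh(OH)(cod)]2 (cat.), (S)-MeO-F12-BIPHEP (cat.), 6 (2 equiv), toluene/H2O, 30 °C
Reagents that add atoms: none
Why: Hayashi–Miyaura rhodium-catalysed asymmetric 1,4-addition of an arylboronic acid to a chromone whose carbonyl is activated by the internal 5-OH···O=C4 hydrogen bond; the chiral bisphosphine should direct the aryl group to the Re face of C2, which sets 2S, and the base-free medium avoids pyranone opening and desilylation.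

**Step 5**
Reactants: 7 (2S)-2-[3,4-bis(TBSO)-5-methoxyphenyl]-7-(TBSO)-5-hydroxychroman-4-one
Product: 8 (2S)-2-[3,4-bis(TBSO)-5-methoxyphenyl]-7-(TBSO)-5-hydroxy-6-iodochroman-4-one
Conditions: benzyltrimethylammonium dichloroiodate (1.05 equiv), CaCO3, CH2Cl2/MeOH, rt, dark
Reagents that add atoms: benzyltrimethylammonium dichloroiodate, C[N+](C)(C)Cc1ccccc1.Cl[I-]Cl
Why: Electrophilic aromatic iodination of a phenol with a dichloroiodate salt, a reagent known to iodinate 5-hydroxy-7-alkoxyflavones ortho to the chelated hydroxyl; C6 is the only open ortho position of O5 and the silylated B ring is far less activated than the free-phenol A ring.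

**Step 6**
Reactants: 8 (2S)-2-[3,4-bis(TBSO)-5-methoxyphenyl]-7-(TBSO)-5-hydroxy-6-iodochroman-4-one
Product: 9 (2S)-2-[3,4-bis(TBSO)-5-methoxyphenyl]-5,7-bis(TBSO)-6-iodochroman-4-one
Conditions: TBSOTf (1.2 equiv), 2,6-lutidine, CH2Cl2, −78 → −20 °C
Reagents that add atoms: tert-butyldimethylsilyl triflate, CC(C)(C)[Si](C)(C)OS(=O)(=O)C(F)(F)F
Why: Silyl triflate with a hindered pyridine is the usual silylation of a hydrogen-bonded, ortho-flanked phenol; it removes the only acidic proton before the organozinc is made, under conditions too weakly basic to open the pyranone or epimerise C2.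

**Step 7**
Reactants: 10 geranyl acetate [(2E)-3,7-dimethylocta-2,6-dien-1-yl acetate]
Product: 11 (2E)-5-[(2R)-3,3-dimethyloxiran-2-yl]-3-methylpent-2-en-1-yl acetate
Conditions: Shi ketone derived from D-fructose (0.3 equiv), Oxone, K2CO3, Bu4NHSO4, MeCN/dimethoxymethane, aq. Na2B4O7/EDTA buffer, 0 °C
Reagents that add atoms: potassium peroxymonosulfate (Oxone), [K+].[O-]S(=O)(=O)OO
Why: Shi asymmetric epoxidation (chiral dioxirane, spiro transition state) should oxidise the electron-rich 6,7-olefin in preference to the acetate-deactivated 2,3-olefin and, by the established sense for trisubstituted olefins, give the 6R epoxide.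

**Step 8**
Reactants: 11 (2E)-5-[(2R)-3,3-dimethyloxiran-2-yl]-3-methylpent-2-en-1-yl acetate
Product: 12 (2E,6R)-6-hydroxy-3,7-dimethylocta-2,7-dien-1-yl acetate
Conditions: Al(OiPr)3 (1.5 equiv), toluene, 110 °C
Reagents that add atoms: none
Why: Aluminium isopropoxide-mediated isomerisation of a trisubstituted epoxide to the allylic alcohol; syn removal of a methyl proton through a cyclic transition state breaks only the C7–O bond, so the C6–O bond and its R configuration are retained.

**Step 9**
Reactants: 12 (2E,6R)-6-hydroxy-3,7-dimethylocta-2,7-dien-1-yl acetate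
Product: 13 (2E,6R)-6-(TBSO)-3,7-dimethylocta-2,7-dien-1-yl acetate
Conditions: TBSCl, imidazole, DMF, rt
Reagents that add atoms: tert-butyldimethylsilyl chloride, CC(C)(C)[Si](C)(C)Cl
Why: Routine silylation of a secondary alcohol, which keeps the hydroxyl from quenching the organozinc in step 10 and is removed together with the aryl silyl ethers.

**Step 10**
Reactants: 9 (2S)-2-[3,4-bis(TBSO)-5-methoxyphenyl]-5,7-bis(TBSO)-6-iodochroman-4-one; 13 (2E,6R)-6-(TBSO)-3,7-dimethylocta-2,7-dien-1-yl acetate
Product: 15 (2S)-2-[3,4-bis(TBSO)-5-methoxyphenyl]-5,7-bis(TBSO)-6-[(2E,6R)-6-(TBSO)-3,7-dimethylocta-2,7-dien-1-yl]chroman-4-one, via arylzinc iodide 14 (not isolated)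
Conditions: Zn dust (activated by 1,2-dibromoethane/TMSCl), LiCl, THF, 50 °C; supernatant transferred to 13 and Pd(PPh3)4 (5 mol%), THF, 25 → 40 °C
Reagents that add atoms: none
Why: Zinc inserts oxidatively into the C6–I bond (LiCl-assisted) to give arylzinc 14, which tolerates the C4 ketone and brings no base that could open the pyranone at C2; Pd(0) ionises the primary allylic acetate of 13 to the syn η3-allyl complex derived from the E olefin, transmetalation from zinc follows, and reductive elimination joins C6 to the unsubstituted CH2 terminus. The closest known reaction type is the Negishi palladium-catalysed allyl–aryl coupling of arylzinc reagents with geranyl- and neryl-type electrophiles. No ring is closed and no stereocentre is created; C2 (S) and C6'' (R) are carried through unchanged. Three selectivities are needed: position on the A ring (fixed by the C6 iodine, itself placed by the chelated 5-OH), α over γ attack (the γ terminus C3'' is fully substituted and the aryl group is flanked by two silyloxy groups, so bond formation at CH2 should prevail), and retention of the 2''E geometry (syn/anti exchange would have to pass through the tertiary η1-allyl at C3'', which should be slower than coupling). The silyl ether at C6'' is not a leaving group for Pd(0), so only the acetate terminus should react.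

**Step 11**
Reactants: 15 (2S)-2-[3,4-bis(TBSO)-5-methoxyphenyl]-5,7-bis(TBSO)-6-[(2E,6R)-6-(TBSO)-3,7-dimethylocta-2,7-dien-1-yl]chroman-4-one
Product: 16 (2S)-2-(3,4-dihydroxy-5-methoxyphenyl)-5,7-dihydroxy-6-[(2E,6R)-6-hydroxy-3,7-dimethylocta-2,7-dien-1-yl]chroman-4-one
Conditions: HF·pyridine, pyridine, THF, 0 °C → rt
Reagents that add atoms: none
Why: Fluoride-mediated cleavage of the four aryl and one secondary alkyl TBS ethers under buffered, non-basic conditions, which should leave the base-labile C2 centre, the catechol, the allylic alcohol and the ortho-allylphenol (no acid-induced chroman closure) intact.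

**Compound list**

1 | 5,7-dihydroxy-4H-chromen-4-one | O=c1ccoc2cc(O)cc(O)c12 | starting material
2 | 7-(TBSO)-5-hydroxy-4H-chromen-4-one | O=c1ccoc2cc(O[Si](C)(C)C(C)(C)C)cc(O)c12 | intermediate
3 | 3-methoxybenzene-1,2-diol | COc1cccc(O)c1O | starting material
4 | 1,2-bis(TBSO)-3-methoxybenzene | COc1cccc(O[Si](C)(C)C(C)(C)C)c1O[Si](C)(C)C(C)(C)C | intermediate
5 | 2-[3,4-bis(TBSO)-5-methoxyphenyl]-4,4,5,5-tetramethyl-1,3,2-dioxaborolane (not isolated) | COc1cc(B2OC(C)(C)C(C)(C)O2)cc(O[Si](C)(C)C(C)(C)C)c1O[Si](C)(C)C(C)(C)C | intermediate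
6 | [3,4-bis(TBSO)-5-methoxyphenyl]boronic acid | COc1cc(B(O)O)cc(O[Si](C)(C)C(C)(C)C)c1O[Si](C)(C)C(C)(C)C | intermediate
7 | (2S)-2-[3,4-bis(TBSO)-5-methoxyphenyl]-7-(TBSO)-5-hydroxychroman-4-one | O=C1C[C@@H](c2cc(O[Si](C)(C)C(C)(C)C)c(O[Si](C)(C)C(C)(C)C)c(OC)c2)Oc2cc(O[Si](C)(C)C(C)(C)C)cc(O)c21 | intermediate
8 | (2S)-2-[3,4-bis(TBSO)-5-methoxyphenyl]-7-(TBSO)-5-hydroxy-6-iodochroman-4-one | O=C1C[C@@H](c2cc(O[Si](C)(C)C(C)(C)C)c(O[Si](C)(C)C(C)(C)C)c(OC)c2)Oc2cc(O[Si](C)(C)C(C)(C)C)c(I)c(O)c21 | intermediate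
9 | (2S)-2-[3,4-bis(TBSO)-5-methoxyphenyl]-5,7-bis(TBSO)-6-iodochroman-4-one | O=C1C[C@@H](c2cc(O[Si](C)(C)C(C)(C)C)c(O[Si](C)(C)C(C)(C)C)c(OC)c2)Oc2cc(O[Si](C)(C)C(C)(C)C)c(I)c(O[Si](C)(C)C(C)(C)C)c21 | intermediate
10 | geranyl acetate | CC(=O)OC/C=C(\C)CCC=C(C)C | starting material
11 | (2E)-5-[(2R)-3,3-dimethyloxiran-2-yl]-3-methylpent-2-en-1-yl acetate | CC(=O)OC/C=C(\C)CC[C@H]1OC1(C)C | intermediate
12 | (2E,6R)-6-hydroxy-3,7-dimethylocta-2,7-dien-1-yl acetate | CC(=O)OC/C=C(\C)CC[C@@H](O)C(C)=C | intermediate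
13 | (2E,6R)-6-(TBSO)-3,7-dimethylocta-2,7-dien-1-yl acetate | CC(=O)OC/C=C(\C)CC[C@@H](O[Si](C)(C)C(C)(C)C)C(C)=C | intermediate
14 | C6 arylzinc iodide of 9 (not isolated) | O=C1C[C@@H](c2cc(O[Si](C)(C)C(C)(C)C)c(O[Si](C)(C)C(C)(C)C)c(OC)c2)Oc2cc(O[Si](C)(C)C(C)(C)C)c([Zn]I)c(O[Si](C)(C)C(C)(C)C)c21 | intermediate
15 | (2S)-2-[3,4-bis(TBSO)-5-methoxyphenyl]-5,7-bis(TBSO)-6-[(2E,6R)-6-(TBSO)-3,7-dimethylocta-2,7-dien-1-yl]chroman-4-one | O=C1C[C@@H](c2cc(O[Si](C)(C)C(C)(C)C)c(O[Si](C)(C)C(C)(C)C)c(OC)c2)Oc2cc(O[Si](C)(C)C(C)(C)C)c(C/C=C(\C)CC[C@@H](O[Si](C)(C)C(C)(C)C)C(C)=C)c(O[Si](C)(C)C(C)(C)C)c21 | intermediate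
16 | (2S)-2-(3,4-dihydroxy-5-methoxyphenyl)-5,7-dihydroxy-6-[(2E,6R)-6-hydroxy-3,7-dimethylocta-2,7-dien-1-yl]chroman-4-one | O=C1C[C@@H](c2cc(O)c(O)c(OC)c2)Oc2cc(O)c(C/C=C(\C)CC[C@@H](O)C(C)=C)c(O)c21 | target

**Step count and risks**

Total step count: 11. Longest linear sequence: 7 steps (steps 2, 3, 4, 5, 6, 10, 11, from 3-methoxycatechol).

Steps most likely to fail:

1. Step 10. What may go wrong: slow zinc insertion at the electron-rich C6–I bond flanked by two silyloxy groups, with protonolysis of the arylzinc (loss of the C6 handle); or transmetalation too slow to outrun syn/anti exchange of the allyl complex. The fallback uses tin in place of zinc and needs no metal insertion. It sets out from 9, which is converted by palladium-catalysed stannylation (Me3Sn–SnMe3, Pd(PPh3)4, toluene, 100 °C) into the aryltrimethylstannane F1. Stille–Migita coupling of F1 with the allylic acetate 13 (Pd2(dba)3, tri(2-furyl)phosphine, LiCl, NMP, 50 °C) comes back to the route at 15.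

2. Step 4. What may go wrong: incomplete facial discrimination at C2, and protodeboronation when insertion into the electron-rich chromone is slow. The fallback replaces asymmetric induction by resolution. It sets out from 2 and 6: an achiral Pd(II)/2,2'-bipyridine-catalysed conjugate addition gives the racemic flavanone F2. Noyori asymmetric transfer hydrogenation run as a kinetic resolution (RuCl(p-cymene)[(R,R)-TsDPEN], HCO2H/Et3N 5:2, EtOAc, rt, about half conversion) is expected to reduce the 2R enantiomer to the cis-(2R,4R)-flavan-4-ol F3, which is removed by chromatography. The unreduced (2S)-flavanone is 7, where the route is rejoined.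

3. Step 5. What may go wrong: loss of positional control, that is attack para to the 5-hydroxyl (C8), iodination of the B ring, or double iodination. The fallback delivers the chain from O5 and uses no halogen. It sets out from 13 and 7: methanolysis of 13 (K2CO3, MeOH, 0 °C) gives the allylic alcohol F4. Mitsunobu etherification of the 5-hydroxyl of 7 with F4 (PPh3, DIAD, THF, 0 °C) gives the 5-O-allyl ether F5. A clay-promoted [1,3] shift (montmorillonite K10, CH2Cl2, 0 °C) from O5 to its only open ortho carbon gives the C6-allylated phenol F6. Desilylation of F6 under the conditions of step 11 comes back to the route at 16.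

**Further compounds**

F1 | step 10 | (2S)-2-[3,4-bis(TBSO)-5-methoxyphenyl]-5,7-bis(TBSO)-6-(trimethylstannyl)chroman-4-one | O=C1C[C@@H](c2cc(O[Si](C)(C)C(C)(C)C)c(O[Si](C)(C)C(C)(C)C)c(OC)c2)Oc2cc(O[Si](C)(C)C(C)(C)C)c([Sn](C)(C)C)c(O[Si](C)(C)C(C)(C)C)c21
F2 | step 4 | racemic 2-[3,4-bis(TBSO)-5-methoxyphenyl]-7-(TBSO)-5-hydroxychroman-4-one | O=C1CC(c2cc(O[Si](C)(C)C(C)(C)C)c(O[Si](C)(C)C(C)(C)C)c(OC)c2)Oc2cc(O[Si](C)(C)C(C)(C)C)cc(O)c21
F3 | step 4 | (2R,4R)-2-[3,4-bis(TBSO)-5-methoxyphenyl]-7-(TBSO)chromane-4,5-diol | O[C@@H]1C[C@H](c2cc(O[Si](C)(C)C(C)(C)C)c(O[Si](C)(C)C(C)(C)C)c(OC)c2)Oc2cc(O[Si](C)(C)C(C)(C)C)cc(O)c21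
F4 | step 5 | (2E,6R)-6-(TBSO)-3,7-dimethylocta-2,7-dien-1-ol | OC/C=C(\C)CC[C@@H](O[Si](C)(C)C(C)(C)C)C(C)=C
F5 | step 5 | (2S)-2-[3,4-bis(TBSO)-5-methoxyphenyl]-7-(TBSO)-5-{[(2E,6R)-6-(TBSO)-3,7-dimethylocta-2,7-dien-1-yl]oxy}chroman-4-one | O=C1C[C@@H](c2cc(O[Si](C)(C)C(C)(C)C)c(O[Si](C)(C)C(C)(C)C)c(OC)c2)Oc2cc(O[Si](C)(C)C(C)(C)C)cc(OC/C=C(\C)CC[C@@H](O[Si](C)(C)C(C)(C)C)C(C)=C)c21
F6 | step 5 | (2S)-2-[3,4-bis(TBSO)-5-methoxyphenyl]-7-(TBSO)-5-hydroxy-6-[(2E,6R)-6-(TBSO)-3,7-dimethylocta-2,7-dien-1-yl]chroman-4-one | O=C1C[C@@H](c2cc(O[Si](C)(C)C(C)(C)C)c(O[Si](C)(C)C(C)(C)C)c(OC)c2)Oc2cc(O[Si](C)(C)C(C)(C)C)c(C/C=C(\C)CC[C@@H](O[Si](C)(C)C(C)(C)C)C(C)=C)c(O)c21
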